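**Plan**

- Enabling feature: in ring C the C4 ketone carbon and the C3 carbinol carbon are direct neighbours and both derive from carbonyl groups, which is an acyloin pattern. Ring C can therefore be cut at C3–C4 into a ring A aryl aldehyde (C4) and an α-aryl-α-aryloxy acetaldehyde (C3) attached through O1.
- Retrosynthetic cuts, in order: the four O–benzyl bonds; C3–C4 (umpolung closure); O1–C2 (phenoxide plus α-bromo arylacetate); C4–C4a (ortho-formylation); the bond between the C6 methylene carbon and its 4-oxyphenyl ring (aryl Grignard addition to the formyl group of 2,4,6-trihydroxybenzaldehyde, then deoxygenation).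
- Forward: the three benzene rings are bought. A mirror-symmetric 3,5-dibenzyloxy-4-benzylphenol is built first, so formylation can give only the 6-benzyl series and not the 8-benzyl series. O-alkylation, reduction of ester and aldehyde to a diol, and double oxidation give the racemic dialdehyde. Ring C is the only ring made, and it closes in the key step. Hydrogenolysis ends the route.
- Stereochemistry: both centres arise in the key step. C3 comes from the chiral aminoindanol-derived triazolylidene, C2 from dynamic kinetic resolution of the enolisable side-chain aldehyde, and the 2,3-trans relation from the diequatorial half-chair. No later step touches them.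

Key step: step 12

Assumption: the absolute sense of induction of the aminoindanol-derived triazolium salt cannot be derived for this new substrate class. The (5aR,10bS) salt is written throughout, and its equally available mirror image is to be used if a trial closure delivers the antipode.

**Step 1**
Reactants: 1 2,4,6-trihydroxybenzaldehyde
Product: 2 4-(allyloxy)-2,6-dihydroxybenzaldehyde
Conditions: allyl bromide (1.0 equiv), KHCO3, DMF, 40 °C
Reagents that add atoms: allyl bromide, C=CCBr
Why: Williamson etherification under acidity control: the para hydroxyl is the most acidic of the three and the only one that cannot hydrogen-bond to the formyl oxygen, so bicarbonate and one equivalent of halide should etherify it alone, as known for the 4-O-monoalkylation of acylphloroglucinols.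

**Step 2**
Reactants: 2 4-(allyloxy)-2,6-dihydroxybenzaldehyde
Product: 3 4-(allyloxy)-2,6-bis(benzyloxy)benzaldehyde
Conditions: BnBr (2.5 equiv), K2CO3, DMF, 60 °C
Reagents that add atoms: benzyl bromide, BrCc1ccccc1
Why: Exhaustive Williamson benzylation, in which carbonate in warm DMF overcomes the chelation of the two ortho hydroxyls while the allyl ether stays far below Claisen rearrangement temperatures.

**Step 3**
Reactants: 3 4-(allyloxy)-2,6-bis(benzyloxy)benzaldehyde; 4 1-(benzyloxy)-4-bromobenzene
Product: 6 [4-(allyloxy)-2,6-bis(benzyloxy)phenyl][4-(benzyloxy)phenyl]methanol (racemic), via 4-(benzyloxy)phenylmagnesium bromide 5 (not isolated)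
Conditions: 4, Mg, THF, reflux; then 3, THF, 0 °C to rt; aqueous work-up
Reagents that add atoms: magnesium, [Mg] (held only by 5)
Why: Grignard addition to an aryl aldehyde that carries only ether groups; the carbinol centre forms racemic and is erased in step 4.

**Step 4**
Reactants: 6 [4-(allyloxy)-2,6-bis(benzyloxy)phenyl][4-(benzyloxy)phenyl]methanol
Product: 7 5-(allyloxy)-1,3-bis(benzyloxy)-2-[4-(benzyloxy)benzyl]benzene
Conditions: Et3SiH, CF3CO2H, CH2Cl2, −20 to 0 °C
Reagents that add atoms: none
Why: Ionic hydrogenation: acid ionises the carbinol to a cation stabilised by four alkoxy groups across both rings and the silane delivers hydride, while aryl benzyl ethers and the unactivated allyl double bond do not react at this temperature.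

**Step 5**
Reactants: 7 5-(allyloxy)-1,3-bis(benzyloxy)-2-[4-(benzyloxy)benzyl]benzene
Product: 8 3,5-bis(benzyloxy)-4-[4-(benzyloxy)benzyl]phenol
Conditions: Pd(PPh3)4 (cat.), morpholine, THF, rt
Reagents that add atoms: none
Why: Tsuji–Trost deallylation: zerovalent palladium ionises only the allyl aryl ether and morpholine captures the allyl group, so the three benzyl ethers remain and a phenol with a mirror plane through C1 and C4 results.

**Step 6**
Reactants: 8 3,5-bis(benzyloxy)-4-[4-(benzyloxy)benzyl]phenol
Product: 9 2,4-bis(benzyloxy)-3-[4-(benzyloxy)benzyl]-6-hydroxybenzaldehyde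
Conditions: MgCl2, Et3N, (CH2O)n, MeCN, reflux; then 1 M HCl
Reagents that add atoms: paraformaldehyde (formaldehyde unit), C=O
Why: Casnati–Skattebøl ortho-formylation: formaldehyde is delivered inside the magnesium phenoxide to an ortho carbon and a second formaldehyde takes up hydride, and since the two ortho positions are equivalent and para is blocked, only one regioisomer, with the benzyl group at the future C6, can form.

**Step 7**
Reactants: 10 4-(benzyloxy)phenylacetic acid
Product: 11 methyl 4-(benzyloxy)phenylacetate
Conditions: MeOH, H2SO4 (cat.), reflux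
Reagents that add atoms: methanol, CO
Why: Fischer esterification, to which the aryl benzyl ether is inert.

**Step 8**
Reactants: 11 methyl 4-(benzyloxy)phenylacetate
Product: 13 methyl 2-bromo-2-[4-(benzyloxy)phenyl]acetate (racemic), via trimethylsilyl ketene acetal 12 (not isolated)
Conditions: LiN(SiMe3)2, Me3SiCl, THF, −78 °C; then NBS, −78 to 0 °C
Reagents that add atoms: N-bromosuccinimide, O=C1CCC(=O)N1Br; chlorotrimethylsilane, C[Si](C)(C)Cl (silyl group held only by 12)
Why: Polar α-bromination of an ester through its silyl ketene acetal, chosen over a Wohl–Ziegler reaction because it spares the O-benzyl methylene and the electron-rich ring; the new centre is racemic, as wanted.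

**Step 9**
Reactants: 9 2,4-bis(benzyloxy)-3-[4-(benzyloxy)benzyl]-6-hydroxybenzaldehyde; 13 methyl 2-bromo-2-[4-(benzyloxy)phenyl]acetate
Product: 14 methyl 2-{3,5-bis(benzyloxy)-4-[4-(benzyloxy)benzyl]-2-formylphenoxy}-2-[4-(benzyloxy)phenyl]acetate (racemic)
Conditions: K2CO3, DMF, rt to 40 °C
Reagents that add atoms: none
Why: Williamson etherification (SN2) of a salicylaldehyde phenoxide with an activated secondary α-bromo arylacetate, the opening step of the classical 2-arylbenzofuran synthesis, run near room temperature so that the follow-up aldol closure does not start; the future C2 is racemic by design.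

**Step 10**
Reactants: 14 methyl 2-{3,5-bis(benzyloxy)-4-[4-(benzyloxy)benzyl]-2-formylphenoxy}-2-[4-(benzyloxy)phenyl]acetate
Product: 15 2-{3,5-bis(benzyloxy)-4-[4-(benzyloxy)benzyl]-2-(hydroxymethyl)phenoxy}-2-[4-(benzyloxy)phenyl]ethanol (racemic)
Conditions: LiAlH4, THF, 0 °C; aqueous work-up
Reagents that add atoms: none
Why: LiAlH4 reduction of ester and aldehyde in one operation brings both carbons to the same level and makes masking of the aryl aldehyde unnecessary; the ethers are inert and the racemic centre is not touched.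

**Step 11**
Reactants: 15 2-{3,5-bis(benzyloxy)-4-[4-(benzyloxy)benzyl]-2-(hydroxymethyl)phenoxy}-2-[4-(benzyloxy)phenyl]ethanol
Product: 16 2,4-bis(benzyloxy)-3-[4-(benzyloxy)benzyl]-6-{1-[4-(benzyloxy)phenyl]-2-oxoethoxy}benzaldehyde (racemic dialdehyde)
Conditions: 2-iodoxybenzoic acid (IBX, 3 equiv), DMSO–THF, rt
Reagents that add atoms: none
Why: Oxidation of primary alcohols with a hypervalent iodine reagent under neutral conditions stops at the aldehyde, and the electron-rich benzylic alcohol should go first, so that the reactive side-chain aldehyde does not meet a free hydroxyl; the centre next to the new aldehyde is labile, which the next step exploits.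

**Step 12**
Reactants: 16 2,4-bis(benzyloxy)-3-[4-(benzyloxy)benzyl]-6-{1-[4-(benzyloxy)phenyl]-2-oxoethoxy}benzaldehyde (racemic)
Product: 18 (2R,3R)-5,7-bis(benzyloxy)-6-[4-(benzyloxy)benzyl]-2-[4-(benzyloxy)phenyl]-3-hydroxychroman-4-one, via Breslow enaminol 17 (not isolated)
Conditions: (5aR,10bS)-2-(pentafluorophenyl)-5a,10b-dihydro-4H,6H-indeno[2,1-b][1,2,4]triazolo[4,3-d][1,4]oxazin-2-ium tetrafluoroborate (20 mol %), i-Pr2NEt (20 mol %), 4 Å molecular sieves, toluene, 0 °C to rt, argon
Reagents that add atoms: the triazolium tetrafluoroborate, c1[n+](-c2c(F)c(F)c(F)c(F)c2F)nc2n1[C@H]1c3ccccc3C[C@H]1OC2.F[B-](F)(F)F (its carbene unit is held only by 17 and is released again)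
Why: Proposed new method: the triazolylidene adds to the ring A aldehyde, proton transfer gives enaminol 17, its nucleophilic carbon (future C4) attacks the side-chain aldehyde carbon (future C3) in a 6-exo-trig closure of ring C, and collapse of the adduct releases the carbene and leaves the C4 ketone beside the C3 carbinol. The closest known reactions are the triazolium-catalysed intramolecular crossed benzoin of 2-(2-oxoalkoxy)benzaldehydes to 3-hydroxychroman-4-ones, the carbene-catalysed cyclisation of dialdehydes to cyclic acyloins, and dynamic kinetic resolutions of configurationally labile carbonyl acceptors by intramolecular benzoin closure, but an aldehyde acceptor that carries the labile centre in this ring system has not been shown. C3 is set by the catalyst, whose indane wall shields one face of 17 while the hydrogen bond from the enaminol O–H to the acceptor oxygen fixes which face of the side-chain carbonyl is presented. C2 is set by dynamic kinetic resolution: the α-aryl-α-aryloxy aldehyde racemises through its enol under the amine base, and only its R antipode can enter that catalyst-defined half-chair with the 4-benzyloxyphenyl group pseudo-equatorial, which gives the 2,3-trans (2R,3R) product, also the more stable diastereomer. The step needs the acyl anion to arise at the aryl aldehyde only, and the substrate helps because the side-chain aldehyde is α-branched and inductively activated by O1, the profile of aldehydes that act as acceptors rather than donors in crossed benzoin reactions, while the small, electron-poor N-pentafluorophenyl carbene binds ortho-alkoxybenzaldehydes well and adds reversibly, so that unproductive adducts can revert. Catalytic weak base in toluene keeps aldol closure of the side-chain enolate onto the ring A aldehyde and ring-opening epimerisation of 18 slow.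

**Step 13**
Reactants: 18 (2R,3R)-5,7-bis(benzyloxy)-6-[4-(benzyloxy)benzyl]-2-[4-(benzyloxy)phenyl]-3-hydroxychroman-4-one
Product: 19 gericudranin E, (2R,3R)-3,5,7-trihydroxy-6-(4-hydroxybenzyl)-2-(4-hydroxyphenyl)chroman-4-one
Conditions: H2 (1 atm), Pd/C (10 wt % Pd), THF–MeOH, rt
Reagents that add atoms: none
Why: Hydrogenolysis of aryl benzyl ethers over palladium, well known for benzylated dihydroflavonols: the neutral medium leaves C2 and C3 untouched, and the C4 ketone, the C2–O1 bond and the diarylmethane react much more slowly than the O-benzyl groups.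

**Compound list**

1 | 2,4,6-trihydroxybenzaldehyde | O=Cc1c(O)cc(O)cc1O | starting material
2 | 4-(allyloxy)-2,6-dihydroxybenzaldehyde | O=Cc1c(O)cc(OCC=C)cc1O | intermediate
3 | 4-(allyloxy)-2,6-bis(benzyloxy)benzaldehyde | O=Cc1c(OCc2ccccc2)cc(OCC=C)cc1OCc1ccccc1 | intermediate
4 | 1-(benzyloxy)-4-bromobenzene | Brc1ccc(OCc2ccccc2)cc1 | starting material
5 | 4-(benzyloxy)phenylmagnesium bromide (not isolated) | Br[Mg]c1ccc(OCc2ccccc2)cc1 | intermediate
6 | [4-(allyloxy)-2,6-bis(benzyloxy)phenyl][4-(benzyloxy)phenyl]methanol, racemic | OC(c1ccc(OCc2ccccc2)cc1)c1c(OCc2ccccc2)cc(OCC=C)cc1OCc1ccccc1 | intermediate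
7 | 5-(allyloxy)-1,3-bis(benzyloxy)-2-[4-(benzyloxy)benzyl]benzene | C=CCOc1cc(OCc2ccccc2)c(Cc2ccc(OCc3ccccc3)cc2)c(OCc2ccccc2)c1 | intermediate
8 | 3,5-bis(benzyloxy)-4-[4-(benzyloxy)benzyl]phenol | Oc1cc(OCc2ccccc2)c(Cc2ccc(OCc3ccccc3)cc2)c(OCc2ccccc2)c1 | intermediate
9 | 2,4-bis(benzyloxy)-3-[4-(benzyloxy)benzyl]-6-hydroxybenzaldehyde | O=Cc1c(O)cc(OCc2ccccc2)c(Cc2ccc(OCc3ccccc3)cc2)c1OCc1ccccc1 | intermediate
10 | 4-(benzyloxy)phenylacetic acid | OC(=O)Cc1ccc(OCc2ccccc2)cc1 | starting material
11 | methyl 4-(benzyloxy)phenylacetate | COC(=O)Cc1ccc(OCc2ccccc2)cc1 | intermediate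
12 | 1-methoxy-1-(trimethylsilyloxy)-2-[4-(benzyloxy)phenyl]ethene, silyl ketene acetal (not isolated) | COC(O[Si](C)(C)C)=Cc1ccc(OCc2ccccc2)cc1 | intermediate
13 | methyl 2-bromo-2-[4-(benzyloxy)phenyl]acetate, racemic | COC(=O)C(Br)c1ccc(OCc2ccccc2)cc1 | intermediate
14 | methyl 2-{3,5-bis(benzyloxy)-4-[4-(benzyloxy)benzyl]-2-formylphenoxy}-2-[4-(benzyloxy)phenyl]acetate, racemic | COC(=O)C(Oc1cc(OCc2ccccc2)c(Cc2ccc(OCc3ccccc3)cc2)c(OCc2ccccc2)c1C=O)c1ccc(OCc2ccccc2)cc1 | intermediate
15 | 2-{3,5-bis(benzyloxy)-4-[4-(benzyloxy)benzyl]-2-(hydroxymethyl)phenoxy}-2-[4-(benzyloxy)phenyl]ethanol, racemic | OCC(Oc1cc(OCc2ccccc2)c(Cc2ccc(OCc3ccccc3)cc2)c(OCc2ccccc2)c1CO)c1ccc(OCc2ccccc2)cc1 | intermediate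
16 | 2,4-bis(benzyloxy)-3-[4-(benzyloxy)benzyl]-6-{1-[4-(benzyloxy)phenyl]-2-oxoethoxy}benzaldehyde, racemic (key-step precursor) | O=Cc1c(OCc2ccccc2)c(Cc2ccc(OCc3ccccc3)cc2)c(OCc2ccccc2)cc1OC(C=O)c1ccc(OCc2ccccc2)cc1 | intermediate
17 | Breslow enaminol from the ring A aldehyde of 16 and the (5aR,10bS)-triazolylidene; side-chain centre labile, enol geometry undefined (not isolated) | OC(=C1N(c2c(F)c(F)c(F)c(F)c2F)N=C2CO[C@@H]3Cc4ccccc4[C@@H]3N12)c1c(OCc2ccccc2)c(Cc2ccc(OCc3ccccc3)cc2)c(OCc2ccccc2)cc1OC(C=O)c1ccc(OCc2ccccc2)cc1 | intermediate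
18 | (2R,3R)-5,7-bis(benzyloxy)-6-[4-(benzyloxy)benzyl]-2-[4-(benzyloxy)phenyl]-3-hydroxychroman-4-one (key-step product) | O=C1c2c(cc(OCc3ccccc3)c(Cc3ccc(OCc4ccccc4)cc3)c2OCc2ccccc2)O[C@H](c2ccc(OCc3ccccc3)cc2)[C@H]1O | intermediate
19 | gericudranin E, (2R,3R)-3,5,7-trihydroxy-6-(4-hydroxybenzyl)-2-(4-hydroxyphenyl)chroman-4-one | O=C1c2c(cc(O)c(Cc3ccc(O)cc3)c2O)O[C@H](c2ccc(O)cc2)[C@H]1O | target

**Step count**

Total step count: 13.
Longest linear sequence: 11 steps (steps 1–6 and 9–13, from 1). Steps 7 and 8 form the side branch.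

**Steps most likely to fail**

First, step 12, the key step. Several processes compete with the wanted closure:
- The carbene may add to the less hindered side-chain aldehyde, and the resulting enaminol may then expel the ring A phenoxide, an internal redox esterification.
- Enaminol formation at the di-ortho-substituted, electron-rich ring A aldehyde may be sluggish.
- The base may induce aldol closure of the side-chain enolate onto the ring A aldehyde.
- Enantiopurity may be lost if closure outruns racemisation or if the product re-opens by retro-benzoin.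

The fallback is the known chalcone epoxide route to dihydroflavonols. It leaves the route at 9 and returns at 18. NaH and MeOCH2Cl in DMF convert 9 into the methoxymethyl ether F1. MeMgBr gives the secondary carbinol F2, and IBX gives the acetophenone F3. Claisen–Schmidt condensation with commercial 4-(benzyloxy)benzaldehyde (KOH, EtOH) gives the (E)-chalcone F4. Juliá–Colonna epoxidation (poly-L-leucine, urea–H2O2, DBU, THF) gives the (2R,3S)-epoxy ketone F5. HCl in MeOH–THF then removes the acetal, and the freed phenol opens the epoxide at the activated benzylic carbon. C3 keeps the configuration of the epoxide α-carbon and C2 settles trans to it, which gives 18.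

Second, step 11. Three things may go wrong: the very electron-rich benzylic alcohol may ionise; a lactol may form after the first oxidation and be over-oxidised; and the dialdehyde may degrade during isolation by aldol reaction or hydration. The fallback avoids the diol altogether. It leaves at 14 and returns at 16. HC(OMe)3 with catalytic p-toluenesulfonic acid in MeOH masks the aryl aldehyde as the dimethyl acetal F6. i-Bu2AlH in toluene at −78 °C stops at the acetal aldehyde F7, helped by the α-aryloxy group that stabilises the tetrahedral aluminium adduct. Pyridinium p-toluenesulfonate in aqueous acetone then unmasks the highly labile electron-rich aryl acetal just before the key step, which gives 16.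

Third, step 1. The competing processes are over-alkylation, etherification of an ortho hydroxyl, and C-allylation of the phloroglucinol nucleus. The fallback selects by size under non-basic conditions instead of by acidity. It leaves at 1 and returns at 8 in the same number of operations. i-Pr3SiCl and imidazole in DMF silylate the only unhindered hydroxyl to give the 4-O-triisopropylsilyl ether F8. Mitsunobu benzylation (BnOH, PPh3, DIAD, THF) gives the dibenzyl ether F9 without exposing the silyl ether to carbonate. Addition of 5 gives the diaryl carbinol F10, Et3SiH with CF3CO2H gives the silyl-protected diarylmethane F11, and Bu4NF in THF frees 8.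

**Further compounds**

F1 | step 12 | 2,4-bis(benzyloxy)-3-[4-(benzyloxy)benzyl]-6-(methoxymethoxy)benzaldehyde | O=Cc1c(OCOC)cc(OCc2ccccc2)c(Cc2ccc(OCc3ccccc3)cc2)c1OCc1ccccc1
F2 | step 12 | 1-{2,4-bis(benzyloxy)-3-[4-(benzyloxy)benzyl]-6-(methoxymethoxy)phenyl}ethanol, racemic | CC(O)c1c(OCOC)cc(OCc2ccccc2)c(Cc2ccc(OCc3ccccc3)cc2)c1OCc1ccccc1
F3 | step 12 | 1-{2,4-bis(benzyloxy)-3-[4-(benzyloxy)benzyl]-6-(methoxymethoxy)phenyl}ethanone | CC(=O)c1c(OCOC)cc(OCc2ccccc2)c(Cc2ccc(OCc3ccccc3)cc2)c1OCc1ccccc1
F4 | step 12 | (E)-1-{2,4-bis(benzyloxy)-3-[4-(benzyloxy)benzyl]-6-(methoxymethoxy)phenyl}-3-[4-(benzyloxy)phenyl]prop-2-en-1-one | O=C(/C=C/c1ccc(OCc2ccccc2)cc1)c1c(OCOC)cc(OCc2ccccc2)c(Cc2ccc(OCc3ccccc3)cc2)c1OCc1ccccc1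
F5 | step 12 | {2,4-bis(benzyloxy)-3-[4-(benzyloxy)benzyl]-6-(methoxymethoxy)phenyl}{(2R,3S)-3-[4-(benzyloxy)phenyl]oxiran-2-yl}methanone | O=C([C@@H]1O[C@H]1c1ccc(OCc2ccccc2)cc1)c1c(OCOC)cc(OCc2ccccc2)c(Cc2ccc(OCc3ccccc3)cc2)c1OCc1ccccc1
F6 | step 11 | methyl 2-{3,5-bis(benzyloxy)-4-[4-(benzyloxy)benzyl]-2-(dimethoxymethyl)phenoxy}-2-[4-(benzyloxy)phenyl]acetate, racemic | COC(=O)C(Oc1cc(OCc2ccccc2)c(Cc2ccc(OCc3ccccc3)cc2)c(OCc2ccccc2)c1C(OC)OC)c1ccc(OCc2ccccc2)cc1
F7 | step 11 | 2-{3,5-bis(benzyloxy)-4-[4-(benzyloxy)benzyl]-2-(dimethoxymethyl)phenoxy}-2-[4-(benzyloxy)phenyl]acetaldehyde, racemic | O=CC(Oc1cc(OCc2ccccc2)c(Cc2ccc(OCc3ccccc3)cc2)c(OCc2ccccc2)c1C(OC)OC)c1ccc(OCc2ccccc2)cc1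
F8 | step 1 | 2,6-dihydroxy-4-[(triisopropylsilyl)oxy]benzaldehyde | O=Cc1c(O)cc(O[Si](C(C)C)(C(C)C)C(C)C)cc1O
F9 | step 1 | 2,6-bis(benzyloxy)-4-[(triisopropylsilyl)oxy]benzaldehyde | O=Cc1c(OCc2ccccc2)cc(O[Si](C(C)C)(C(C)C)C(C)C)cc1OCc1ccccc1
F10 | step 1 | {2,6-bis(benzyloxy)-4-[(triisopropylsilyl)oxy]phenyl}[4-(benzyloxy)phenyl]methanol, racemic | OC(c1ccc(OCc2ccccc2)cc1)c1c(OCc2ccccc2)cc(O[Si](C(C)C)(C(C)C)C(C)C)cc1OCc1ccccc1
F11 | step 1 | {3,5-bis(benzyloxy)-4-[4-(benzyloxy)benzyl]phenoxy}triisopropylsilane | CC(C)[Si](Oc1cc(OCc2ccccc2)c(Cc2ccc(OCc3ccccc3)cc2)c(OCc2ccccc2)c1)(C(C)C)C(C)C
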